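**Retrosynthetic overview**
- Last C–C bond: the C4–C8 interflavan bond, made by a Lewis-acid Friedel–Crafts reaction of a 4β-alkoxy tri-O-benzyl-epiafzelechin with penta-O-benzyl-epigallocatechin, then global hydrogenolysis.
- The C4 leaving group comes from DDQ oxidation of tri-O-benzyl-epiafzelechin; its cis C2/C3 pair is set in one step by asymmetric hydrogenation with dynamic kinetic resolution of the racemic flavan-3-one.
- Key disconnection: C4–C4a of the flavan-3-one. Ring A attacks an alpha-oxo gold carbene made from a terminal alkyne and an N-oxide; this is an enolonium equivalent, with the alpha-carbon of the C3 ketone acting as the electrophile.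
- The alkyne precursor is an aryl propargyl ether from Mitsunobu union of 3,5-bis(benzyloxy)phenol (ring A) with the propargylic alcohol from 4-(benzyloxy)benzaldehyde (ring B) and ethynylmagnesium bromide.
- Ring order: rings A and B and the whole lower flavan (rings D, E, F, from natural epigallocatechin) are carried in preformed; ring C is the only ring built, in step 3.

Assumption: in step 4 the sense of induction is taken by analogy with 2-arylcyclohexanones and the same catalyst family; if it proves opposite, the mirror-image catalyst is used.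

**Step 1**
Reactants: 1 4-(benzyloxy)benzaldehyde; 2 ethynylmagnesium bromide
Product: 3 (±)-1-[4-(benzyloxy)phenyl]prop-2-yn-1-ol
Conditions: THF, 0 °C to rt; then H2O
Reagents that add atoms: none
Why: Grignard 1,2-addition of the alkynyl nucleophile to the aldehyde; the carbinol is racemic on purpose because this center (later C2) is reset in step 4.

**Step 2**
Reactants: 3 (±)-1-[4-(benzyloxy)phenyl]prop-2-yn-1-ol; 4 3,5-bis(benzyloxy)phenol
Product: 5 (±)-1,3-bis(benzyloxy)-5-({1-[4-(benzyloxy)phenyl]prop-2-yn-1-yl}oxy)benzene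
Conditions: PPh3, DIAD, THF, 0 °C to rt
Reagents that add atoms: none
Why: Mitsunobu etherification, in which the phenol (pKa about 10) displaces the activated propargylic oxygen and reacts at O, not at the ring carbons as acid-promoted propargylation would.

**Step 3**
Reactants: 5 (±)-1,3-bis(benzyloxy)-5-({1-[4-(benzyloxy)phenyl]prop-2-yn-1-yl}oxy)benzene
Product: 7 (±)-5,7-bis(benzyloxy)-2-[4-(benzyloxy)phenyl]chroman-3-one, via alpha-oxo gold carbene 6 (not isolated)
Conditions: (Me4tBuXPhos)AuNTf2 (5 mol %), 2,6-dibromopyridine N-oxide (1.5 equiv), ClCH2CH2Cl, rt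
Reagents that add atoms: 2,6-dibromopyridine N-oxide, [O-][n+]1c(Br)cccc1Br
Why: Gold-catalysed alkyne oxidation with intramolecular Friedel–Crafts closure (the known chroman-3-one synthesis from aryl propargyl ethers): the N-oxide adds to the internal alkyne carbon and N–O cleavage gives carbene 6, whose carbon (future C4, normally a nucleophilic enolate carbon) is electrophilic and is attacked by the triply oxygen-activated ring A carbon ortho to the ether, closing ring C; C2 stays racemic.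

**Step 4**
Reactants: 7 (±)-5,7-bis(benzyloxy)-2-[4-(benzyloxy)phenyl]chroman-3-one
Product: 8 (2R,3R)-5,7-bis(benzyloxy)-2-[4-(benzyloxy)phenyl]chroman-3-ol (5,7,4'-tri-O-benzyl-(−)-epiafzelechin)
Conditions: H2 (50 atm), RuCl2[(R)-Xyl-SDP][(S,S)-DPEN] (1 mol %), KOtBu (10 mol %), iPrOH/toluene, rt
Reagents that add atoms: none
Why: Proposed new method: the C2–H is alpha to the ketone, benzylic and alpha-oxygenated, so tert-butoxide racemises C2 quickly while the chiral ruthenium hydride reduces the (2R)-ketone faster and from the face opposite the C2 aryl group, giving the cis (2R,3R) alcohol and setting C2 and C3 together; the closest known reaction type is Noyori-type hydrogenation with dynamic kinetic resolution of racemic 2-arylcycloalkanones and alpha-aryloxy ketones to cis alcohols.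

**Step 5**
Reactants: 8 (2R,3R)-5,7-bis(benzyloxy)-2-[4-(benzyloxy)phenyl]chroman-3-ol
Product: 9 (2R,3R,4S)-5,7-bis(benzyloxy)-2-[4-(benzyloxy)phenyl]-4-(2-ethoxyethoxy)chroman-3-ol
Conditions: DDQ (2 equiv), 2-ethoxyethanol (10 equiv), CH2Cl2, rt
Reagents that add atoms: 2-ethoxyethanol, CCOCCO
Why: DDQ benzylic oxidation: hydride abstraction at C4 gives a cation stabilised by the ring A oxygens, and the alcohol adds anti to the axial 3-OH, so the 4β (3,4-trans) ether forms; aryl benzyl ethers and C2–H are not touched.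

**Step 6**
Reactants: 10 (−)-epigallocatechin
Product: 11 (2R,3R)-5,7-bis(benzyloxy)-2-[3,4,5-tris(benzyloxy)phenyl]chroman-3-ol (5,7,3',4',5'-penta-O-benzyl-(−)-epigallocatechin)
Conditions: BnBr (5.5 equiv), K2CO3 (6 equiv), DMF, −10 °C to rt, argon
Reagents that add atoms: benzyl bromide, BrCc1ccccc1
Why: Williamson etherification of the five phenols only (the secondary 3-OH is not deprotonated by carbonate); low temperature and exclusion of air avoid C2 epimerisation and pyrogallol oxidation, so no stereocenter changes.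

**Step 7**
Reactants: 9 (2R,3R,4S)-5,7-bis(benzyloxy)-2-[4-(benzyloxy)phenyl]-4-(2-ethoxyethoxy)chroman-3-ol; 11 5,7,3',4',5'-penta-O-benzyl-(−)-epigallocatechin
Product: 12 5,7,4'-tri-O-benzyl-epiafzelechin-(4β→8)-5,7,3',4',5'-penta-O-benzyl-epigallocatechin, upper unit (2R,3R,4R), lower unit (2R,3R)
Conditions: TMSOTf (0.1 equiv), CH2Cl2, −78 to −40 °C; 11 in threefold excess (recovered)
Reagents that add atoms: none
Why: Lewis-acid-promoted Friedel–Crafts alkylation: ionisation at C4 gives the ring A-stabilised cation and C8 of 11 (more reactive than C6) attacks anti to the axial 3-OH, setting C4 as 4β (3,4-trans, 4R); the excess of 11 suppresses self-condensation of 9.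

**Step 8**
Reactants: 12 5,7,4'-tri-O-benzyl-epiafzelechin-(4β→8)-5,7,3',4',5'-penta-O-benzyl-epigallocatechin
Product: 13 epiafzelechin-(4β→8)-epigallocatechin (CNP0290824.1)
Conditions: H2 (1 atm), Pd(OH)2/C (20 wt %), THF/MeOH/H2O, rt
Reagents that add atoms: none
Why: Catalytic hydrogenolysis of the eight aryl benzyl ethers; the interflavan bond and all five stereocenters are not affected under these neutral conditions.

**Compound list**
1 | 4-(benzyloxy)benzaldehyde | O=Cc1ccc(OCc2ccccc2)cc1 | starting material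
2 | ethynylmagnesium bromide | C#C[Mg]Br | starting material
3 | (±)-1-[4-(benzyloxy)phenyl]prop-2-yn-1-ol (racemic) | OC(C#C)c1ccc(OCc2ccccc2)cc1 | intermediate
4 | 3,5-bis(benzyloxy)phenol | Oc1cc(OCc2ccccc2)cc(OCc2ccccc2)c1 | starting material
5 | (±)-1,3-bis(benzyloxy)-5-({1-[4-(benzyloxy)phenyl]prop-2-yn-1-yl}oxy)benzene (racemic) | C#CC(Oc1cc(OCc2ccccc2)cc(OCc2ccccc2)c1)c1ccc(OCc2ccccc2)cc1 | intermediate
6 | alpha-oxo gold carbene, cationic (Me4tBuXPhos)Au=CH–C(=O)–CH(OAr)Ar' complex with NTf2 counter-ion (racemic, not isolated) | CC(C)c1cc(C(C)C)c(-c2c(C)c(C)c(C)c(C)c2[P+](C(C)(C)C)(C(C)(C)C)[Au]=CC(=O)C(Oc2cc(OCc3ccccc3)cc(OCc3ccccc3)c2)c2ccc(OCc3ccccc3)cc2)c(C(C)C)c1.O=S(=O)([N-]S(=O)(=O)C(F)(F)F)C(F)(F)F | intermediate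
7 | (±)-5,7-bis(benzyloxy)-2-[4-(benzyloxy)phenyl]chroman-3-one (racemic) | O=C1Cc2c(OCc3ccccc3)cc(OCc3ccccc3)cc2OC1c1ccc(OCc2ccccc2)cc1 | intermediate
8 | (2R,3R)-5,7-bis(benzyloxy)-2-[4-(benzyloxy)phenyl]chroman-3-ol | O(Cc1ccccc1)c1ccc(cc1)[C@H]1Oc2cc(OCc3ccccc3)cc(OCc3ccccc3)c2C[C@H]1O | intermediate
9 | (2R,3R,4S)-5,7-bis(benzyloxy)-2-[4-(benzyloxy)phenyl]-4-(2-ethoxyethoxy)chroman-3-ol | O(Cc1ccccc1)c1ccc(cc1)[C@H]1Oc2cc(OCc3ccccc3)cc(OCc3ccccc3)c2[C@H](OCCOCC)[C@H]1O | intermediate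
10 | (−)-epigallocatechin, (2R,3R)-2-(3,4,5-trihydroxyphenyl)chroman-3,5,7-triol | O[C@@H]1Cc2c(O)cc(O)cc2O[C@@H]1c1cc(O)c(O)c(O)c1 | starting material
11 | (2R,3R)-5,7-bis(benzyloxy)-2-[3,4,5-tris(benzyloxy)phenyl]chroman-3-ol | O[C@@H]1Cc2c(OCc3ccccc3)cc(OCc3ccccc3)cc2O[C@@H]1c1cc(OCc2ccccc2)c(OCc2ccccc2)c(OCc2ccccc2)c1 | intermediate
12 | 5,7,4'-tri-O-benzyl-epiafzelechin-(4β→8)-5,7,3',4',5'-penta-O-benzyl-epigallocatechin, (2R,3R,4R) upper and (2R,3R) lower unit | O(Cc1ccccc1)c1ccc([C@H]2Oc3cc(OCc4ccccc4)cc(OCc4ccccc4)c3[C@H](c3c(OCc4ccccc4)cc(OCc4ccccc4)c4c3O[C@H](c3cc(OCc5ccccc5)c(OCc5ccccc5)c(OCc5ccccc5)c3)[C@H](O)C4)[C@H]2O)cc1 | intermediate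
13 | epiafzelechin-(4β→8)-epigallocatechin, (2R,2'R,3R,3'R,4R)-2-(4-hydroxyphenyl)-2'-(3,4,5-trihydroxyphenyl)-4,8'-bichromane-3,3',5,5',7,7'-hexol | Oc1ccc([C@H]2Oc3cc(O)cc(O)c3[C@H](c3c(O)cc(O)c4c3O[C@H](c3cc(O)c(O)c(O)c3)[C@H](O)C4)[C@H]2O)cc1 | target

**Count and risks**
Total steps: 8. Longest linear sequence: 7 steps (steps 1, 2, 3, 4, 5, 7, 8).

The three steps most likely to fail:

Risk in step 3 (gold carbene ring closure). The very electron-rich ring A may attack the gold-activated alkyne directly (6-endo hydroarylation), the doubly activated propargylic C–O bond may ionise, or the carbene may be oxidised a second time. Fallback, from 5 back to 7: 5 is cyclised without oxidant (PtCl2, toluene, 80 °C) to (±)-5,7-bis(benzyloxy)-2-[4-(benzyloxy)phenyl]-2H-chromene F1. Hydroboration–oxidation (BH3·THF, then NaOH/H2O2) adds anti to the C2 aryl group and gives (±)-2,3-trans-5,7-bis(benzyloxy)-2-[4-(benzyloxy)phenyl]chroman-3-ol F2. Dess–Martin oxidation of F2 gives ketone 7.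

Risk in step 4 (hydrogenation with dynamic kinetic resolution). The substrate class is untested; enantioselectivity, cis selectivity and the stability of the ketone to base are uncertain. Fallback, from 7 back to 8: 7 is reduced with LiBH(sec-Bu)3 and LiBr in THF at −78 °C to the racemic cis alcohol (±)-cis-5,7-bis(benzyloxy)-2-[4-(benzyloxy)phenyl]chroman-3-ol F3. F3 is esterified with (S)-methoxy(phenyl)acetic acid (DCC, DMAP). The (2R,3R)-chromanyl (S)-methoxy(phenyl)acetate F4 is separated by chromatography from the (2S,3S)-chromanyl (S)-methoxy(phenyl)acetate F5. Saponification of F4 (LiOH, THF/MeOH/H2O) gives 8.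

Risk in step 7 (interflavan coupling). Electrophile 9 can alkylate itself or the product, some 4→6 isomer may form, and an excess of 11 is needed. Fallback, from 8 back to 13: 8 is brominated at C8 (NBS, CH2Cl2, −78 °C) to 8-bromo-5,7,4'-tri-O-benzyl-epiafzelechin F6, so the electrophile can no longer act as a nucleophile at C8. DDQ and 2-ethoxyethanol convert F6 into 8-bromo-4β-(2-ethoxyethoxy)-5,7,4'-tri-O-benzyl-epiafzelechin F7. F7 is coupled with one equivalent of 11 (TMSOTf, CH2Cl2, −78 °C) to 8-bromo-5,7,4'-tri-O-benzyl-epiafzelechin-(4β→8)-5,7,3',4',5'-penta-O-benzyl-epigallocatechin F8. Hydrogenolysis of F8 (H2, Pd(OH)2/C, Et3N) removes the bromine together with the benzyl groups and gives 13.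

**Further compounds**
F1 | step 3 | (±)-5,7-bis(benzyloxy)-2-[4-(benzyloxy)phenyl]-2H-chromene (racemic) | C1(c2ccc(OCc3ccccc3)cc2)Oc2cc(OCc3ccccc3)cc(OCc3ccccc3)c2C=C1
F2 | step 3 | (±)-2,3-trans-5,7-bis(benzyloxy)-2-[4-(benzyloxy)phenyl]chroman-3-ol (racemate, both enantiomers written) | O[C@H]1Cc2c(OCc3ccccc3)cc(OCc3ccccc3)cc2O[C@@H]1c1ccc(OCc2ccccc2)cc1.O[C@@H]1Cc2c(OCc3ccccc3)cc(OCc3ccccc3)cc2O[C@H]1c1ccc(OCc2ccccc2)cc1
F3 | step 4 | (±)-cis-5,7-bis(benzyloxy)-2-[4-(benzyloxy)phenyl]chroman-3-ol (racemate, both enantiomers written) | O[C@@H]1Cc2c(OCc3ccccc3)cc(OCc3ccccc3)cc2O[C@@H]1c1ccc(OCc2ccccc2)cc1.O[C@H]1Cc2c(OCc3ccccc3)cc(OCc3ccccc3)cc2O[C@H]1c1ccc(OCc2ccccc2)cc1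
F4 | step 4 | (2R,3R)-5,7-bis(benzyloxy)-2-[4-(benzyloxy)phenyl]chroman-3-yl (S)-methoxy(phenyl)acetate | O(Cc1ccccc1)c1ccc(cc1)[C@H]1Oc2cc(OCc3ccccc3)cc(OCc3ccccc3)c2C[C@H]1OC(=O)[C@@H](OC)c1ccccc1
F5 | step 4 | (2S,3S)-5,7-bis(benzyloxy)-2-[4-(benzyloxy)phenyl]chroman-3-yl (S)-methoxy(phenyl)acetate | O(Cc1ccccc1)c1ccc(cc1)[C@@H]1Oc2cc(OCc3ccccc3)cc(OCc3ccccc3)c2C[C@@H]1OC(=O)[C@@H](OC)c1ccccc1
F6 | step 7 | 8-bromo-5,7,4'-tri-O-benzyl-epiafzelechin, (2R,3R)-5,7-bis(benzyloxy)-2-[4-(benzyloxy)phenyl]-8-bromochroman-3-ol | O(Cc1ccccc1)c1ccc(cc1)[C@H]1Oc2c(Br)c(OCc3ccccc3)cc(OCc3ccccc3)c2C[C@H]1O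
F7 | step 7 | 8-bromo-4β-(2-ethoxyethoxy)-5,7,4'-tri-O-benzyl-epiafzelechin, (2R,3R,4S) | O(Cc1ccccc1)c1ccc(cc1)[C@H]1Oc2c(Br)c(OCc3ccccc3)cc(OCc3ccccc3)c2[C@H](OCCOCC)[C@H]1O
F8 | step 7 | 8-bromo-5,7,4'-tri-O-benzyl-epiafzelechin-(4β→8)-5,7,3',4',5'-penta-O-benzyl-epigallocatechin | O(Cc1ccccc1)c1ccc([C@H]2Oc3c(Br)c(OCc4ccccc4)cc(OCc4ccccc4)c3[C@H](c3c(OCc4ccccc4)cc(OCc4ccccc4)c4c3O[C@H](c3cc(OCc5ccccc5)c(OCc5ccccc5)c(OCc5ccccc5)c3)[C@H](O)C4)[C@H]2O)cc1
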